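I have 0.056 M of substrate in the flask, and I want every mole of it booked at 8.0 s: still there, or turned into target, side product or over-reaction product.

substrate 0.056 M; gas phase 2.2 mM (held); time 8.0 s

    gas phase ⇌ dissolved gas, rate k1*(csat - [dissolved gas]) (k1 = 2.1 /s, csat = 2.2 mM)
    substrate + dissolved gas → target (k2 = 40 /M/s)
    substrate → side product (k3 = 0.052 /s)
    dissolved gas + target → over-reaction product (k4 = 36 /M/s)

1. target at 8.0 s, in percent of the substrate charged
2. the change that raises the amount of target at 8.0 s, in percent of the substrate charged most ("none" if none brings more than 2 percentage points) (dusk / autumn / none)
3. amount of target at 8.0 s, in percent of the substrate charged, after dusk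

- dusk: doubling the transfer coefficient of step 1, all else as stated
- autumn: doubling the saturation concentration of gas phase, all else as stated

- at the start none of the gas is dissolved
- run time (flask): 8.0 s

1. I freeze [dissolved gas]. Its level relaxes in about 0.230 s, far shorter than the run, so I hold supply equal to uptake by the charged substrate. The frozen gas level is the transfer coefficient times the saturation concentration, divided by the transfer coefficient plus the rate constant of the target step times [substrate]. This gives 1.06 mM.

2. With that level, substrate falls in a pseudo-first-order way with constant 0.0946 /s, so the first entry is 46.9 % left.

3. The rest splits between the target route, 0.0426 /s, and the side route, 0.052 /s. That books 29.2 % as side product and 23.9 % as target formed.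

4. Target is lost at 0.0383 /s. I take it to grow steadily, so that it holds on average half its final amount. Then 15.3 % of what formed moves on, which books 3.66 % as over-reaction product and leaves 20.2 % as target. The books close at 100 %.

5. For dusk I reckon a frozen level of 1.43 mM, and the same ledger gives 24.3 % target. For autumn I reckon 2.13 mM, and the ledger gives 28.7 %, so I choose autumn, the higher of the two.

The forecast, a little above my figure for this flask, gives 20.6 %, then 24.3 % after dusk, and names autumn, with the ground: “Doubling csat doubles the dissolved gas outright”.

The simulation gives 20.9 %, names autumn with a gain of 8.8 percentage points against 3.9 points for dusk, and gives 24.8 % after dusk.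

In this flask the frozen level 1.06 mM stands beside a reading of 1.05 mM at 0.800 s, and the reading climbs above it to 1.29 mM at 8.00 s. The neighbouring flask holds 0.14 M of substrate, with the time and the rest unchanged. There the frozen level is 0.600 mM, lower than here, and the same ledger leaves 54.4 % substrate, books 31.2 % side product and keeps 13.1 % target. The simulated neighbouring flask holds 53 % substrate, 31.0 % side product and 14.4 % target.

The numbers are those of an exercise; what happens was integrated by code.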